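**Retrosynthetic overview**
1. Feature: in benzofuran numbering C4, C7 and C7a of the six-membered ring (C3a–C4–C5–C6–C7–C7a) carry oxygen in the 1,2,4-pattern of hydroxyquinol, so this ring is carried as a benzene ring with bromine on C7a, between the C3a arm and the C7 oxygen, and is dearomatised late.
2. Key disconnection O1–C7a: palladium-catalysed intramolecular etherification of the C2 alcohol with the C7a bromide closes the five-membered ring with the C2–O bond untouched. Ring order: benzene (bought), dihydrofuran (step 8), dearomatised six-membered ring (steps 14–17).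
3. Precursor: the C3–C3a bond comes from the ortho-lithiated bromoarene and a terminal epoxide. The C2/C1' pair comes from Sharpless epoxidation of (2Z,6E)-farnesol and inversion at C2 by Payne transposition, run through the triol because the trisubstituted 2,3-epoxide dominates the Payne equilibrium.
4. The arene oxygens are set so that the phenol freed for oxidation is on C7 (MOM ether) and the methyl ether is on C4. PhI(OAc)2/MeOH then gives the C7 ketone and the C4 dimethyl ketal, C7 is reduced before C4 is unmasked, and no cyclohex-2-ene-1,4-dione (a hydroquinone tautomer) is formed.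
5. The chain-end E-methyl group is oxidised to the acid right after ring closure, on the robust arene, and carried as a 2-(trimethylsilyl)ethyl ester; fluoride followed by mild acid frees the acid, the tertiary alcohol and the C4 ketone in the last step.

Key step: step 8

Assumption: (2Z,6E)-farnesol and 2-bromo-4-methoxyphenol are taken as purchasable single isomers; the 2Z geometry is what lets epoxidation followed by inversion at C2 deliver the (2S,1'S) pair.

**Step 1**
Reactants: 1 2-bromo-4-methoxyphenol
Product: 2 2-bromo-4-methoxy-1-(methoxymethoxy)benzene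
Conditions: MOMCl, i-Pr2NEt, CH2Cl2, 0 °C → rt
Reagents that add atoms: chloromethyl methyl ether, COCCl
Why: Williamson-type O-alkylation of the phenoxide gives the MOM acetal, which is stable to the bases, Lewis acid and oxidants used up to step 13.

**Step 2**
Reactants: 3 (2Z,6E)-farnesol
Product: 4 (2R,3S)-2,3-epoxy-(6E)-farnesol
Conditions: Ti(OiPr)4 (10 mol %), diethyl D-(−)-tartrate (12 mol %), t-BuOOH (decane), 4 Å MS, CH2Cl2, −20 °C
Reagents that add atoms: tert-butyl hydroperoxide, CC(C)(C)OO
Why: Sharpless asymmetric epoxidation touches only the allylic-alcohol double bond, and with the D-tartrate the Z-olefin should give the (2R,3S) epoxide, which fixes farnesol C3 (the later C1') in its final configuration.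

**Step 3**
Reactants: 4 (2R,3S)-2,3-epoxy-(6E)-farnesol
Product: 6 (2S,3S,6E)-3,7,11-trimethyldodeca-6,10-diene-1,2,3-triol, via Payne epoxide 5 (not isolated)
Conditions: NaOH (0.5 M aq), t-BuOH, 75 °C
Reagents that add atoms: water, O
Why: Payne rearrangement with hydroxide trapping: the C1 alkoxide opens the epoxide at C2 with inversion to the terminal epoxide 5, present only in small equilibrium amount but opened irreversibly by hydroxide at its CH2 end, so the triol forms with C2 inverted and C3 untouched (direct hydroxide attack at C2 of 4 gives the same triol).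

**Step 4**
Reactants: 6 (2S,3S,6E)-3,7,11-trimethyldodeca-6,10-diene-1,2,3-triol
Product: 7 primary mono-tosylate of 6 (C1–OTs; C2 and C3 hydroxyls free)
Conditions: TsCl (1.05 equiv), Et3N, Bu2SnO (2 mol %), CH2Cl2, 0 °C → rt
Reagents that add atoms: p-toluenesulfonyl chloride, Cc1ccc(S(=O)(=O)Cl)cc1
Why: tin-acetal-catalysed regioselective sulfonylation of a 1,2-diol activates only the primary hydroxyl, leaving the secondary and tertiary hydroxyls free.

**Step 5**
Reactants: 7 primary mono-tosylate of 6
Product: 5 (2S,5E)-6,10-dimethyl-2-[(2S)-oxiran-2-yl]undeca-5,9-dien-2-ol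
Conditions: K2CO3 (1.2 equiv), MeOH, 0 °C, short reaction time
Reagents that add atoms: none
Why: intramolecular Williamson (3-exo-tet) displacement of the primary tosylate by the C2 alkoxide keeps the C2–O bond, and weak base, low temperature and short exposure keep the tertiary alkoxide from reversing the Payne rearrangement.

**Step 6**
Reactants: 5 (2S,5E)-6,10-dimethyl-2-[(2S)-oxiran-2-yl]undeca-5,9-dien-2-ol
Product: 8 triethylsilyl ether of 5 (tertiary O–SiEt3, terminal epoxide)
Conditions: Et3SiOTf, 2,6-lutidine, CH2Cl2, −78 °C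
Reagents that add atoms: triethylsilyl trifluoromethanesulfonate, CC[Si](CC)(CC)OS(=O)(=O)C(F)(F)F
Why: silyl triflate with a hindered base silylates the tertiary alcohol, and at −78 °C in buffered medium the epoxide is not opened.

**Step 7**
Reactants: 2 2-bromo-4-methoxy-1-(methoxymethoxy)benzene; 8 triethylsilyl ether of 5
Product: 10 (2S,3S,6E)-1-[2-bromo-6-methoxy-3-(methoxymethoxy)phenyl]-3,7,11-trimethyl-3-[(triethylsilyl)oxy]dodeca-6,10-dien-2-ol, via aryllithium 9 (not isolated)
Conditions: 2 (1.5 equiv), LiN(i-Pr)2 (1.4 equiv), THF, −78 °C, 1 h; then 8 (1.0 equiv), BF3·OEt2 (1.6 equiv), −78 °C; NaHCO3 aq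
Reagents that add atoms: none
Why: directed ortho-lithiation removes the only ring proton next to bromine, further acidified by the flanking methoxy group (held at −78 °C so that LiBr is not lost to an aryne), and the aryllithium opens the BF3-activated monosubstituted epoxide at its CH2 terminus, so C2 and C3 are not touched.

**Step 8**
Reactants: 10 bromoaryl alcohol (C2–OH free, C1'–OSiEt3)
Product: 11 (2S)-2-[(2S,5E)-6,10-dimethyl-2-[(triethylsilyl)oxy]undeca-5,9-dien-2-yl]-4-methoxy-7-(methoxymethoxy)-2,3-dihydro-1-benzofuran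
Conditions: Pd(OAc)2 (5 mol %), 2-(di-tert-butylphosphino)-1,1'-binaphthyl (7 mol %), Cs2CO3 (1.5 equiv), toluene, 70 °C
Reagents that add atoms: none
Why: Pd(OAc)2 is reduced in situ to a zerovalent palladium–phosphine complex that inserts into the C7a–Br bond; carbonate-assisted exchange of bromide for the C2 alkoxide at divalent palladium gives a six-membered aryl(alkoxo)palladacycle, and C–O reductive elimination forms O1–C7a. The closest known reaction is the Buchwald–Hartwig intramolecular etherification of o-bromoaryl-substituted secondary alcohols with bulky dialkylbiarylphosphines. The five-membered ring O1–C2–C3–C3a–C7a closes in an exo sense, the oxygen attacking the palladium-bound aryl carbon from within the palladacycle. No stereocentre is created; C2 and C1' are carried over unchanged because no bond to either carbon is broken. The step needs C–O reductive elimination to beat beta-hydride elimination, which the bulky electron-rich phosphine and the constrained palladacycle favour, and it needs five- rather than six-membered closure, which is secured by C2 carrying the only free hydroxyl (the C1' oxygen is silylated) and by bromine lying between the C3a arm and the C7 oxygen.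

**Step 9**
Reactants: 11 dihydrobenzofuran with the hydrocarbon side chain
Product: 12 (2E,6E,10S)-10-[(2S)-4-methoxy-7-(methoxymethoxy)-2,3-dihydro-1-benzofuran-2-yl]-2,6-dimethyl-10-[(triethylsilyl)oxy]undeca-2,6-dien-1-ol
Conditions: SeO2 (0.3 equiv), t-BuOOH (3 equiv), salicylic acid (0.1 equiv), CH2Cl2, rt, to partial conversion; recovered 11 recycled
Reagents that add atoms: tert-butyl hydroperoxide, CC(C)(C)OO (oxygen passed on through selenium dioxide, O=[Se]=O)
Why: catalytic Riley allylic oxidation (ene reaction, then [2,3]-sigmatropic shift) is selective for the E-methyl group of the terminal isopropylidene unit and should give the E-allylic alcohol; any enal formed converges in step 10.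

**Step 10**
Reactants: 12 terminal E-allylic alcohol
Product: 13 the corresponding (2E)-enal
Conditions: MnO2 (activated, excess), CH2Cl2, rt
Reagents that add atoms: none
Why: MnO2 oxidises allylic alcohols selectively to enals without loss of olefin geometry and leaves ethers, the arene and the isolated olefin alone.

**Step 11**
Reactants: 13 (2E)-enal
Product: 14 the corresponding (2E)-2-methylenoic acid
Conditions: NaClO2, NaH2PO4, 2-methyl-2-butene, t-BuOH/H2O, 0 °C → rt
Reagents that add atoms: sodium chlorite, [Na+].[O-]Cl=O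
Why: Pinnick oxidation converts the enal to the acid while 2-methyl-2-butene scavenges HOCl, which protects the trisubstituted olefin and the electron-rich arene.

**Step 12**
Reactants: 14 (2E)-2-methylenoic acid
Product: 15 2-(trimethylsilyl)ethyl ester of 14
Conditions: 2-(trimethylsilyl)ethanol, DCC, DMAP (cat.), CH2Cl2, 0 °C → rt
Reagents that add atoms: 2-(trimethylsilyl)ethanol, C[Si](C)(C)CCO
Why: Steglich esterification masks the acid against the copper hydride and the borane used later, as an ester that fluoride removes together with the silyl ether.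

**Step 13**
Reactants: 15 2-(trimethylsilyl)ethyl ester with the C7 MOM ether
Product: 16 2-(trimethylsilyl)ethyl (2E,6E,10S)-10-[(2S)-7-hydroxy-4-methoxy-2,3-dihydro-1-benzofuran-2-yl]-2,6-dimethyl-10-[(triethylsilyl)oxy]undeca-2,6-dienoate
Conditions: ZnBr2 (1 equiv), n-PrSH (2 equiv), CH2Cl2, 0 °C, 10 min
Reagents that add atoms: none
Why: Lewis-acid-assisted transfer of the methoxymethyl group to the thiol cleaves aryl MOM ethers within minutes at 0 °C, short enough to spare the hindered tertiary silyl ether, the ester and the olefins.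

**Step 14**
Reactants: 16 C7 phenol with the C4 methyl ether
Product: 17 2-(trimethylsilyl)ethyl (2E,6E,10S)-10-[(2S)-4,4-dimethoxy-7-oxo-2,3,4,7-tetrahydro-1-benzofuran-2-yl]-2,6-dimethyl-10-[(triethylsilyl)oxy]undeca-2,6-dienoate
Conditions: PhI(OAc)2 (1.1 equiv), MeOH, 0 °C
Reagents that add atoms: methanol, CO
Why: hypervalent-iodine oxidative dearomatisation of a 4-methoxyphenol, in which methanol adds at the methoxy-bearing carbon para to the phenol oxygen (C4), should give the p-quinone monoketal with the carbonyl at C7.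

**Step 15**
Reactants: 17 quinone monoketal
Product: 18 2-(trimethylsilyl)ethyl (2E,6E,10S)-10-[(2S)-4,4-dimethoxy-7-oxo-2,3,4,5,6,7-hexahydro-1-benzofuran-2-yl]-2,6-dimethyl-10-[(triethylsilyl)oxy]undeca-2,6-dienoate
Conditions: [(Ph3P)CuH]6 (0.3 equiv), H2O (5 equiv), degassed toluene, 0 °C → rt; filtration through Et3N-deactivated silica
Reagents that add atoms: none
Why: conjugate reduction with Stryker's reagent takes the unhindered disubstituted C5=C6 enone bond, the tetrasubstituted alkoxy-bearing C3a=C7a bond and the alpha-methyl enoate being much slower, and the base-free medium avoids loss of methanol and rearomatisation.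

**Step 16**
Reactants: 18 C7 ketone with the C4 dimethyl ketal
Product: 19 2-(trimethylsilyl)ethyl (2E,6E,10S)-10-[(2S,7R)-7-hydroxy-4,4-dimethoxy-2,3,4,5,6,7-hexahydro-1-benzofuran-2-yl]-2,6-dimethyl-10-[(triethylsilyl)oxy]undeca-2,6-dienoate
Conditions: (S)-2-methyl-CBS-oxazaborolidine (0.2 equiv), catecholborane (1.8 equiv), toluene, −78 °C; MeOH quench, cold NaOH aq wash; crude product used at once
Reagents that add atoms: none
Why: Corey–Bakshi–Shibata reduction with catecholborane (no hydroboration or ester reduction at −78 °C) should set C7 as R under catalyst control, the sp2 carbon C7a acting as the large and C6H2 as the small substituent, while C2 and C1' are too remote to interfere and the basic work-up keeps the allylic ketal.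

**Step 17**
Reactants: 19 (7R)-alcohol with the C4 ketal, silyl ether and silylethyl ester
Product: 21 (2E,6E,10S)-10-hydroxy-10-[(2S,7R)-7-hydroxy-4-oxo-2,3,4,5,6,7-hexahydro-1-benzofuran-2-yl]-2,6-dimethylundeca-2,6-dienoic acid (target), via ketal diol acid 20 (not isolated)
Conditions: tris(dimethylamino)sulfonium difluorotrimethylsilicate (TASF, 4 equiv), DMF, 0 °C → rt; then HCl aq to pH 3, THF, 0 °C
Reagents that add atoms: water, O
Why: fluoride cleaves the tertiary silyl ether and the silylethyl ester (loss of ethene) while C4 is still a base-stable ketal, and mild aqueous acid then hydrolyses the ketal through the O1-stabilised vinylogous oxocarbenium ion to the C4 ketone without touching C7.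

**Compound list**
1 | 2-bromo-4-methoxyphenol | COc1ccc(O)c(Br)c1 | starting material
2 | 2-bromo-4-methoxy-1-(methoxymethoxy)benzene | COCOc1ccc(OC)cc1Br | intermediate
3 | (2Z,6E)-farnesol | OC/C=C(/C)CC/C=C(\C)CCC=C(C)C | starting material
4 | [(2R,3S)-3-[(3E)-4,8-dimethylnona-3,7-dien-1-yl]-3-methyloxiran-2-yl]methanol | OC[C@H]1O[C@@]1(C)CC/C=C(\C)CCC=C(C)C | intermediate
5 | (2S,5E)-6,10-dimethyl-2-[(2S)-oxiran-2-yl]undeca-5,9-dien-2-ol | C/C(=C\CC[C@](C)(O)[C@@H]1CO1)CCC=C(C)C | intermediate
6 | (2S,3S,6E)-3,7,11-trimethyldodeca-6,10-diene-1,2,3-triol | C/C(=C\CC[C@](C)(O)[C@@H](O)CO)CCC=C(C)C | intermediate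
7 | (2S,3S,6E)-2,3-dihydroxy-3,7,11-trimethyldodeca-6,10-dien-1-yl 4-methylbenzenesulfonate | C/C(=C\CC[C@](C)(O)[C@@H](O)COS(=O)(=O)c1ccc(C)cc1)CCC=C(C)C | intermediate
8 | {[(2S,5E)-6,10-dimethyl-2-[(2S)-oxiran-2-yl]undeca-5,9-dien-2-yl]oxy}triethylsilane | C/C(=C\CC[C@](C)(O[Si](CC)(CC)CC)[C@@H]1CO1)CCC=C(C)C | intermediate
9 | [2-bromo-6-methoxy-3-(methoxymethoxy)phenyl]lithium | COCOc1ccc(OC)c([Li])c1Br | intermediate
10 | (2S,3S,6E)-1-[2-bromo-6-methoxy-3-(methoxymethoxy)phenyl]-3,7,11-trimethyl-3-[(triethylsilyl)oxy]dodeca-6,10-dien-2-ol | C/C(=C\CC[C@](C)(O[Si](CC)(CC)CC)[C@@H](O)Cc1c(Br)c(OCOC)ccc1OC)CCC=C(C)C | intermediate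
11 | (2S)-2-[(2S,5E)-6,10-dimethyl-2-[(triethylsilyl)oxy]undeca-5,9-dien-2-yl]-4-methoxy-7-(methoxymethoxy)-2,3-dihydro-1-benzofuran | C/C(=C\CC[C@](C)(O[Si](CC)(CC)CC)[C@@H]1Cc2c(O1)c(OCOC)ccc2OC)CCC=C(C)C | intermediate
12 | (2E,6E,10S)-10-[(2S)-4-methoxy-7-(methoxymethoxy)-2,3-dihydro-1-benzofuran-2-yl]-2,6-dimethyl-10-[(triethylsilyl)oxy]undeca-2,6-dien-1-ol | C/C(=C\CC[C@](C)(O[Si](CC)(CC)CC)[C@@H]1Cc2c(O1)c(OCOC)ccc2OC)CC/C=C(\C)CO | intermediate
13 | (2E,6E,10S)-10-[(2S)-4-methoxy-7-(methoxymethoxy)-2,3-dihydro-1-benzofuran-2-yl]-2,6-dimethyl-10-[(triethylsilyl)oxy]undeca-2,6-dienal | C/C(=C\CC[C@](C)(O[Si](CC)(CC)CC)[C@@H]1Cc2c(O1)c(OCOC)ccc2OC)CC/C=C(\C)C=O | intermediate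
14 | (2E,6E,10S)-10-[(2S)-4-methoxy-7-(methoxymethoxy)-2,3-dihydro-1-benzofuran-2-yl]-2,6-dimethyl-10-[(triethylsilyl)oxy]undeca-2,6-dienoic acid | C/C(=C\CC[C@](C)(O[Si](CC)(CC)CC)[C@@H]1Cc2c(O1)c(OCOC)ccc2OC)CC/C=C(\C)C(=O)O | intermediate
15 | 2-(trimethylsilyl)ethyl (2E,6E,10S)-10-[(2S)-4-methoxy-7-(methoxymethoxy)-2,3-dihydro-1-benzofuran-2-yl]-2,6-dimethyl-10-[(triethylsilyl)oxy]undeca-2,6-dienoate | C/C(=C\CC[C@](C)(O[Si](CC)(CC)CC)[C@@H]1Cc2c(O1)c(OCOC)ccc2OC)CC/C=C(\C)C(=O)OCC[Si](C)(C)C | intermediate
16 | 2-(trimethylsilyl)ethyl (2E,6E,10S)-10-[(2S)-7-hydroxy-4-methoxy-2,3-dihydro-1-benzofuran-2-yl]-2,6-dimethyl-10-[(triethylsilyl)oxy]undeca-2,6-dienoate | C/C(=C\CC[C@](C)(O[Si](CC)(CC)CC)[C@@H]1Cc2c(O1)c(O)ccc2OC)CC/C=C(\C)C(=O)OCC[Si](C)(C)C | intermediate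
17 | 2-(trimethylsilyl)ethyl (2E,6E,10S)-10-[(2S)-4,4-dimethoxy-7-oxo-2,3,4,7-tetrahydro-1-benzofuran-2-yl]-2,6-dimethyl-10-[(triethylsilyl)oxy]undeca-2,6-dienoate | C/C(=C\CC[C@](C)(O[Si](CC)(CC)CC)[C@@H]1CC2=C(O1)C(=O)C=CC2(OC)OC)CC/C=C(\C)C(=O)OCC[Si](C)(C)C | intermediate
18 | 2-(trimethylsilyl)ethyl (2E,6E,10S)-10-[(2S)-4,4-dimethoxy-7-oxo-2,3,4,5,6,7-hexahydro-1-benzofuran-2-yl]-2,6-dimethyl-10-[(triethylsilyl)oxy]undeca-2,6-dienoate | C/C(=C\CC[C@](C)(O[Si](CC)(CC)CC)[C@@H]1CC2=C(O1)C(=O)CCC2(OC)OC)CC/C=C(\C)C(=O)OCC[Si](C)(C)C | intermediate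
19 | 2-(trimethylsilyl)ethyl (2E,6E,10S)-10-[(2S,7R)-7-hydroxy-4,4-dimethoxy-2,3,4,5,6,7-hexahydro-1-benzofuran-2-yl]-2,6-dimethyl-10-[(triethylsilyl)oxy]undeca-2,6-dienoate | C/C(=C\CC[C@](C)(O[Si](CC)(CC)CC)[C@@H]1CC2=C(O1)[C@H](O)CCC2(OC)OC)CC/C=C(\C)C(=O)OCC[Si](C)(C)C | intermediate
20 | (2E,6E,10S)-10-hydroxy-10-[(2S,7R)-7-hydroxy-4,4-dimethoxy-2,3,4,5,6,7-hexahydro-1-benzofuran-2-yl]-2,6-dimethylundeca-2,6-dienoic acid | C/C(=C\CC[C@](C)(O)[C@@H]1CC2=C(O1)[C@H](O)CCC2(OC)OC)CC/C=C(\C)C(=O)O | intermediate
21 | (2E,6E,10S)-10-hydroxy-10-[(2S,7R)-7-hydroxy-4-oxo-2,3,4,5,6,7-hexahydro-1-benzofuran-2-yl]-2,6-dimethylundeca-2,6-dienoic acid (CNP0297149.1) | C/C(=C\CC[C@](C)(O)[C@@H]1CC2=C(O1)[C@H](O)CCC2=O)CC/C=C(\C)C(=O)O | target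

**Step count and risks**
Total steps: 17. Longest linear sequence: 16 steps (3 → 21, steps 2–17).

Steps most likely to fail:

Step 8 (key step). Beta-hydride elimination from the palladium alkoxide (ketone plus debrominated arene) may outrun C–O reductive elimination. Base-induced migration of the triethylsilyl group from the C1' oxygen to the C2 oxygen may also occur, followed by six-membered closure through the tertiary oxygen. The fallback forms the other ring C–O bond (O1–C2) by epoxide opening with double inversion; it sets out from 10 and comes back at 11. Compound 10 is mesylated (MsCl, Et3N, CH2Cl2, 0 °C) to the C2 mesylate F1. Bu4NF in THF removes the silyl group, and the tertiary alkoxide displaces the mesylate with inversion at C2 to give the bromoaryl trisubstituted epoxide F2. Hydroxylation of the aryl bromide (Pd2(dba)3, 2-di-tert-butylphosphino-2',4',6'-triisopropylbiphenyl, KOH, 1,4-dioxane/H2O, 100 °C; hydroxide on divalent palladium has no beta-hydrogen) gives the phenoxide of the epoxy phenol F3. Under the same basic conditions F3 opens the epoxide 5-exo at C2 with a second inversion to the tertiary alcohol F4 (net retention at C2, C1' untouched). Et3SiOTf/2,6-lutidine at −78 °C then returns 11.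

Step 7. The ortho-lithiated bromoarene may lose LiBr to an aryne before the epoxide is opened, diisopropylamine may capture BF3 so that the epoxide is not activated, or BF3 may rearrange the silyloxy epoxide. The fallback uses halogen–magnesium exchange and copper-catalysed opening, without BF3 or free amine; it sets out from 2 and 8 and comes back at 10. Compound 2 is lithiated as before and quenched with iodine to the aryl iodide 2-bromo-3-iodo-4-methoxy-1-(methoxymethoxy)benzene F5. i-PrMgCl·LiCl exchanges the iodine selectively (THF, −40 °C) to the arylmagnesium chloride F6, which is far less prone to aryne formation. CuI (10 mol %) then mediates opening of 8 at its CH2 terminus (−30 → 0 °C) to give 10.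

Step 16. Facial selectivity at the alpha-alkoxy enone carbonyl may be poor, or the Lewis-acidic borane may ionise the allylic ketal, leading to aromatisation. The fallback replaces catalyst control by reduction, separation and recycling; it sets out from 18 and comes back at 19. Luche reduction (NaBH4, CeCl3·7H2O, MeOH, −78 °C; methanol as solvent keeps the ketal) gives 19 together with its C7 epimer, the (7S)-ketal alcohol F7. The diastereomers are separated on Et3N-deactivated silica; 19 goes into step 17, and F7 is oxidised back to 18 with MnO2 and reduced again.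

**Further compounds**
F1 | step 8 | (2S,3S,6E)-1-[2-bromo-6-methoxy-3-(methoxymethoxy)phenyl]-3,7,11-trimethyl-3-[(triethylsilyl)oxy]dodeca-6,10-dien-2-yl methanesulfonate | C/C(=C\CC[C@](C)(O[Si](CC)(CC)CC)[C@@H](OS(C)(=O)=O)Cc1c(Br)c(OCOC)ccc1OC)CCC=C(C)C
F2 | step 8 | 2-bromo-3-{[(2R,3S)-3-[(3E)-4,8-dimethylnona-3,7-dien-1-yl]-3-methyloxiran-2-yl]methyl}-4-methoxy-1-(methoxymethoxy)benzene | COCOc1ccc(OC)c(C[C@H]2O[C@@]2(C)CC/C=C(\C)CCC=C(C)C)c1Br
F3 | step 8 | 2-{[(2R,3S)-3-[(3E)-4,8-dimethylnona-3,7-dien-1-yl]-3-methyloxiran-2-yl]methyl}-3-methoxy-6-(methoxymethoxy)phenol | COCOc1ccc(OC)c(C[C@H]2O[C@@]2(C)CC/C=C(\C)CCC=C(C)C)c1O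
F4 | step 8 | (2S,5E)-2-[(2S)-4-methoxy-7-(methoxymethoxy)-2,3-dihydro-1-benzofuran-2-yl]-6,10-dimethylundeca-5,9-dien-2-ol | C/C(=C\CC[C@](C)(O)[C@@H]1Cc2c(O1)c(OCOC)ccc2OC)CCC=C(C)C
F5 | step 7 | 2-bromo-3-iodo-4-methoxy-1-(methoxymethoxy)benzene | COCOc1ccc(OC)c(I)c1Br
F6 | step 7 | [2-bromo-6-methoxy-3-(methoxymethoxy)phenyl]magnesium chloride | COCOc1ccc(OC)c([Mg]Cl)c1Br
F7 | step 16 | 2-(trimethylsilyl)ethyl (2E,6E,10S)-10-[(2S,7S)-7-hydroxy-4,4-dimethoxy-2,3,4,5,6,7-hexahydro-1-benzofuran-2-yl]-2,6-dimethyl-10-[(triethylsilyl)oxy]undeca-2,6-dienoate | C/C(=C\CC[C@](C)(O[Si](CC)(CC)CC)[C@@H]1CC2=C(O1)[C@@H](O)CCC2(OC)OC)CC/C=C(\C)C(=O)OCC[Si](C)(C)C
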